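common to all: free catalyst 0.250 mM
- blue: substrate 50.0 mM; reagent 125 mM
- green: substrate 30.0 mM; reagent 105 mM
- violet: substrate 150 mM; reagent 125 mM
- teal: substrate 50.0 mM; reagent 250 mM
- red: substrate 13.0 mM; reagent 31.0 mM; time 60 min

| blue run: time / min | blue run: [substrate] / mM | green run: time / min | green run: [substrate] / mM | violet run: time / min | violet run: [substrate] / mM | teal run: time / min | teal run: [substrate] / mM |
|---|---|---|---|---|---|---|---|
| 2.4 | 45.6 | 2.4 | 28.7 | 2.4 | 137.5 | 2.4 | 40.4 |
| 4.1 | 42.8 | 4.1 | 26.2 | 4.1 | 130.2 | 4.1 | 35.2 |
| 7.0 | 37.9 | 7.0 | 23.6 | 7.0 | 118.9 | 7.0 | 28.3 |
| 12 | 32.1 | 12 | 19.8 | 12 | 103.1 | 12 | 19.3 |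
| 21 | 23.1 | 21 | 14.8 | 21 | 85.4 | 21 | 10.2 |
| 35 | 14.3 | 35 | 9.2 | 35 | 67.3 | 35 | 4.6 |
| 60 | 7.0 | 60 | 4.7 | 60 | 51.6 | 60 | 0.7 |

(scatter of a reading: 0.5 mM)

- reaction order in [reagent] at the outset, round the charge of the blue run, defined at two percent of the substrate turned into product
- reaction order in [substrate] at the outset, round the charge of the blue run, defined at two percent of the substrate turned into product (one fixed amount of product, the same in the runs compared)
- the green run starts with 20.0 mM less of substrate and of reagent than the blue run, and with no product. Compared where both hold the same amount of substrate, once fifteen percent of what the green run was charged with has turned into product, is the green run faster, slower or alike (within a tenth)?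
- substrate in the red run at 60 min, as a share of the substrate charged

- Overall: substrate + reagent -> product, with free catalyst as catalyst.
- Constant volume, constant temperature.
- Readings of a species count what is bound in complexes too.
- An order is taken over about fifteen percent of the charge, up and down.

**Frozen excess.** At 60 min the red run is read once, and we want the share of its substrate still present then. One substrate takes one reagent, so the excess D = c(reagent) − c(substrate) stays frozen: 18.0 mM in the red run and 75.0 mM in the blue run. If the rate is k·c(substrate)·c(reagent), the logarithm of c(reagent)/c(substrate) climbs in a straight line of slope k·D. One reading of the blue run, 14.3 mM at 35 min, gives 3.49 × 10⁻⁴ mM⁻¹ min⁻¹. We call this k the flask constant: the rate per unit of c(substrate) and of c(reagent) at a free catalyst charge of 0.250 mM.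

**Other runs.** The teal run, with twice the reagent of the blue run, reads 3.42 × 10⁻⁴ mM⁻¹ min⁻¹ at 12 min, close to the blue value, so we take the reagent order as about one. The violet run, charged with 150 mM of substrate, reads 3.22 × 10⁻⁴ mM⁻¹ min⁻¹ at 35 min, lower than the blue value, so we put the substrate order a little under one.

**Green against blue.** The green run has the same excess as the blue run, so at equal substrate the two hold equal reagent, while the blue run has made 20.0 mM more product. The green run reads 3.49 × 10⁻⁴ mM⁻¹ min⁻¹ at 21 min, close to the blue value, so we expect the two rates to be alike.

**Two extremes.** Suppose c(reagent) in the red run stayed at its charge of 31.0 mM, the pseudo-first-order picture. Then 52.3% of the substrate would remain at 60 min. Frozen instead at the excess of 18.0 mM, which is lower, it would leave 68.6%. Substrate is the limiting reagent in the red run, so c(reagent) there stays between these two values, and on this rate law the red run lies between the two shares. The straight line itself, solved at 60 min, gives our figure of 55.9%.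

**The forecast.** The forecast gives 1 for the reagent order, 0.95 for the substrate order, alike for the green run and 56% for the red run. On green against blue it says: “I see no product inhibition or catalyst decay, so they are alike.”

**The result.** The simulation leaves 56.0% of the substrate in the red run, with orders of 1.0 in reagent and 0.97 in substrate. Where both hold the same amount of substrate, the green run comes out alike, at 1.0 times the rate of the blue run. These steps stood behind the readings.

    free catalyst + substrate ⇌ catalyst-substrate complex, settled at all times (4.950 M⁻¹)
    catalyst-substrate complex + reagent → product + free catalyst (1230 M⁻¹ min⁻¹)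
    free catalyst + impurity → spent catalyst
    2 free catalyst ⇌ resting dimer, settled at all times (17400 M⁻¹)

**Teal again.** The flask constant now goes to the teal run, where the excess is 200 mM. It puts half the substrate charged turned into product at 8.43 min, and the teal run reached that point at 8.66 min.

All runs were computed from invented constants, and the scatter is random.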